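**Retrosynthetic overview**

1. Eremophilane numbering: ring A = C1–C5 and C10, ring B = C5–C10, C14 on C5, C15 on C4, C11–C13 = isopropylidene. The C3 ester is cut last. Its Z-enoate comes from a Still–Gennari olefination of a C3 phosphonopropionate with 2-oxoethyl angelate.
2. C3–OH, C4–H, C9–OH and C10–H are traced to one alpha-face reduction/double hydroboration of the flat eremophila-3,7(11),9-trien-8-one. C8 is then re-oxidised as the only allylic alcohol. The isopropylidene comes from acetone by aldol at C7.
3. Key disconnection C4–C5: an enantioselective palladium-catalysed dearomative alkenylation of an achiral phenol closes ring A. It creates quaternary C5, the only stereocentre that must come from a catalyst.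
4. Enabling feature: in ring B the C8 oxygen stands para to C5, and C5 already bears the C14 methyl. Ring B is therefore a latent 4-methylphenol whose para carbon is nucleophilic and cannot rearomatise. C10 (meta to the oxygen) carries the C1–C2 tether that brings alkenyl carbon C4 within reach.
5. Ring order: ring B is bought as the arene, ring A is closed in the key step, and no further ring is made.

Key step: step 5

Assumption: the ligand antipode named in step 5 is taken to give R at C5; if the sense of induction is opposite, its mirror image is used. Alpha denotes the face opposite C14.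

**Step 1**
Reactants: 1 3-bromo-4-methylphenol
Product: 2 (3-bromo-4-methylphenoxy)triisopropylsilane
Conditions: iPr3SiCl, imidazole, DMF, rt
Reagents that add atoms: triisopropylsilyl chloride CC(C)[Si](Cl)(C(C)C)C(C)C
Why: Standard imidazole-promoted silyl ether formation masks the acidic phenol for the hot Heck step and the strongly basic ylide step, and no stereocentre is involved.

**Step 2**
Reactants: 2 (3-bromo-4-methylphenoxy)triisopropylsilane, 3 allyl alcohol
Product: 4 3-{2-methyl-5-[(triisopropylsilyl)oxy]phenyl}propanal
Conditions: Pd(OAc)2 (5 mol %), P(o-tol)3 (10 mol %), NaHCO3, Bu4NCl, DMF, 90 °C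
Reagents that add atoms: none
Why: Heck arylation of an allylic alcohol, in which carbopalladation at the terminal carbon, beta-hydride elimination toward the carbinol and enol tautomerisation should give the 3-arylpropanal directly.

**Step 3**
Reactants: 4 3-{2-methyl-5-[(triisopropylsilyl)oxy]phenyl}propanal, 5 ethyltriphenylphosphonium iodide
Product: 9 triisopropyl{3-[(3Z)-4-iodopent-3-en-1-yl]-4-methylphenoxy}silane, via ethylidenetriphenylphosphorane 6 (not isolated), via 1-iodoethyltriphenylphosphonium iodide 7 (not isolated), via 1-iodoethylidenetriphenylphosphorane 8 (not isolated)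
Conditions: 5, n-BuLi, THF, 0 °C to rt; I2, THF, -78 °C; NaN(SiMe3)2, -20 °C; then 4, -78 °C
Reagents that add atoms: iodine II
Why: Stork–Zhao-type Wittig olefination with the alpha-iodo ylide should give the Z-2-iodoalk-2-ene (iodine cis to the chain) under kinetic oxaphosphetane control, the geometry that later lets C4 reach C5.

**Step 4**
Reactants: 9 triisopropyl{3-[(3Z)-4-iodopent-3-en-1-yl]-4-methylphenoxy}silane
Product: 10 3-[(3Z)-4-iodopent-3-en-1-yl]-4-methylphenol
Conditions: Bu4NF, AcOH (1:1), THF, 0 °C
Reagents that add atoms: none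
Why: Buffered fluoride desilylation of the aryl silyl ether frees the phenol without touching the alkenyl iodide or its geometry.

**Step 5**
Reactants: 10 3-[(3Z)-4-iodopent-3-en-1-yl]-4-methylphenol
Product: 11 (4aR)-4a,5-dimethyl-7,8-dihydronaphthalen-2(4aH)-one (C8 ketone, C3=C4, C6=C7 and C9=C10 double bonds, 5R)
Conditions: [Pd(cinnamyl)Cl]2 (2.5 mol %), (R)-AntPhos-type P-chiral monophosphine (6 mol %), K2CO3, toluene (0.02 M), 90 °C
Reagents that add atoms: none
Why: Oxidative addition of the C4–I bond to zerovalent palladium (retention, so palladium stays cis to the C1–C2 tether) is followed by carbonate-assisted attack of the phenoxide through its para carbon C5 on divalent palladium and by C(sp2)–C(sp3) reductive elimination, which forms C4–C5, turns the C8 oxygen into the ketone and leaves the C3=C4, C6=C7 and C9=C10 double bonds. The closest known reaction type is the palladium-catalysed enantioselective arylative and alkenylative dearomatisation of 4-alkylphenols that carry the halide on a two-carbon tether at the meta position, which builds 4a-methyl dienones of the phenanthrenone and steroid ring A type with the same tether length. Ring A closes as a six-membered ring by reductive elimination from a seven-membered palladacycle (Pd, C4, C3, C2, C1, C10, C5), a closure open only to the Z-iodide. The single new stereocentre, quaternary C5, is set by the bulky P-chiral monophosphine, which decides which face of the planar phenoxide binds palladium. The step needs C5 over C9 (both would give six-membered rings) and C- over O-alkenylation: C5 is the most electron-rich phenoxide carbon and is further enriched by C14, C9 is squeezed between the oxygen with its cation and the tether, the oxygen cannot reach palladium across the meta bridge, and high dilution suppresses the intermolecular ether. Because C5 bears C14 the dienone cannot rearomatise and should survive the basic medium.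

**Step 6**
Reactants: 11 (4aR)-4a,5-dimethyl-7,8-dihydronaphthalen-2(4aH)-one
Product: 12 (4aR)-4a,5-dimethyl-4,4a,7,8-tetrahydronaphthalen-2(3H)-one
Conditions: H2 (1 atm), RhCl(PPh3)3 (10 mol %), toluene-EtOH, rt
Reagents that add atoms: none
Why: Homogeneous hydrogenation should saturate only the cis-disubstituted C6=C7 bond, as in the classical reduction of steroidal 1,4-dien-3-ones to 4-en-3-ones, because both trisubstituted alkenes bind the rhodium centre too poorly.

**Step 7**
Reactants: 12 (4aR)-4a,5-dimethyl-4,4a,7,8-tetrahydronaphthalen-2(3H)-one, 13 acetone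
Product: 15 (4aR)-3-(2-hydroxypropan-2-yl)-4a,5-dimethyl-4,4a,7,8-tetrahydronaphthalen-2(3H)-one (epimers at C7), via lithium dienolate 14 (not isolated)
Conditions: LiN(iPr)2, THF, -78 °C; 13, -78 °C; aq. NH4Cl
Reagents that add atoms: none
Why: Kinetic alpha-prime deprotonation of the enone at C7 and aldol addition to acetone follow the standard way of bringing C11–C13 into eremophilanes, and the new C7 stereocentre is erased in the next step.

**Step 8**
Reactants: 15 (4aR)-3-(2-hydroxypropan-2-yl)-4a,5-dimethyl-4,4a,7,8-tetrahydronaphthalen-2(3H)-one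
Product: 17 (5R)-eremophila-3,7(11),9-trien-8-one, via tertiary mesylate 16 (not isolated)
Conditions: MsCl, Et3N, CH2Cl2, 0 °C; then DBU, rt
Reagents that add atoms: none
Why: Mesylation through sulfene followed by E1cB elimination uses the acidic C7–H, so only the conjugated tetrasubstituted C7=C11 alkene should form.

**Step 9**
Reactants: 17 (5R)-eremophila-3,7(11),9-trien-8-one
Product: 19 (3R,4R,5R,8S,9S,10R)-eremophil-7(11)-ene-3,8,9-triol (3-alpha, 8-beta, 9-alpha, 10-alpha-H), via trisboryl adduct 18 (not isolated)
Conditions: BH3·THF (4 equiv), THF, 0 °C to rt; then aq. NaOH, H2O2, 0 °C to rt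
Reagents that add atoms: hydrogen peroxide OO
Why: Borane first reduces the cross-conjugated ketone by axial hydride delivery (8-beta alkoxyborane) and then adds syn and anti-Markovnikov (Brown hydroboration-oxidation, retention in the oxidation) to both trisubstituted alkenes from the alpha face, opposite the axial C14 methyl that shields the beta face of both rings, so that C3–OH, C4–H, C9–OH and C10–H (trans fusion) are all set by C5, as in the classical conversion of steroidal 4-en-3-ones into 5-alpha 3-beta,4-alpha-diols, while the tetrasubstituted C7=C11 bond reacts more slowly.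

**Step 10**
Reactants: 19 (3R,4R,5R,8S,9S,10R)-eremophil-7(11)-ene-3,8,9-triol
Product: 20 (3R,4R,5R,9S,10R)-3,9-dihydroxyeremophil-7(11)-en-8-one
Conditions: MnO2 (activated, excess), CH2Cl2, rt
Reagents that add atoms: none
Why: Chemoselective MnO2 oxidation should take only the allylic C8 carbinol, whose axial C–H overlaps with the C7=C11 pi bond, and leave the two saturated equatorial alcohols and all stereocentres untouched.

**Step 11**
Reactants: 21 ethyl 2-[bis(2,2,2-trifluoroethoxy)phosphoryl]propanoate
Product: 22 2-[bis(2,2,2-trifluoroethoxy)phosphoryl]propanoic acid (racemic)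
Conditions: LiOH (1.05 equiv), THF-H2O, 0 °C; then 1 M HCl
Reagents that add atoms: lithium hydroxide [Li+].[OH-]
Why: Saponification with one equivalent of hydroxide in the cold should cleave the activated carboxylic ester faster than the phosphonate esters, the usual access to phosphonoalkanoic acids for on-substrate olefination.

**Step 12**
Reactants: 23 angelic acid ((Z)-2-methylbut-2-enoic acid), 24 2-bromoethanol
Product: 25 2-hydroxyethyl (Z)-2-methylbut-2-enoate
Conditions: Cs2CO3, DMF, rt to 40 °C
Reagents that add atoms: none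
Why: SN2 O-alkylation of the caesium carboxylate never activates the acyl group, so the labile Z geometry of the angelate should be kept.

**Step 13**
Reactants: 25 2-hydroxyethyl (Z)-2-methylbut-2-enoate
Product: 26 2-oxoethyl (Z)-2-methylbut-2-enoate
Conditions: Dess-Martin periodinane, CH2Cl2, 0 °C to rt
Reagents that add atoms: none
Why: Dess–Martin oxidation gives the acyloxyacetaldehyde under neutral conditions that neither isomerise the angelate nor over-oxidise, and the aldehyde is used crude.

**Step 14**
Reactants: 20 (3R,4R,5R,9S,10R)-3,9-dihydroxyeremophil-7(11)-en-8-one, 22 2-[bis(2,2,2-trifluoroethoxy)phosphoryl]propanoic acid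
Product: 27 (3R,4R,5R,9S,10R)-9-hydroxy-8-oxoeremophil-7(11)-en-3-yl 2-[bis(2,2,2-trifluoroethoxy)phosphoryl]propanoate (epimers at the phosphonate carbon)
Conditions: DCC, DMAP (10 mol %), CH2Cl2, 0 °C
Reagents that add atoms: none
Why: Steglich esterification with one equivalent of acid should select the C3 hydroxyl, because the C9 hydroxyl is hydrogen-bonded to the C8 carbonyl, inductively deactivated and crowded by C1 and C10.

**Step 15**
Reactants: 27 (3R,4R,5R,9S,10R)-9-hydroxy-8-oxoeremophil-7(11)-en-3-yl 2-[bis(2,2,2-trifluoroethoxy)phosphoryl]propanoate, 26 2-oxoethyl (Z)-2-methylbut-2-enoate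
Product: 29 target CNP0308665.1, via potassium phosphonate carbanion 28 (not isolated)
Conditions: KN(SiMe3)2 (1.0 equiv), 18-crown-6, THF, -78 °C; then 26, -78 °C
Reagents that add atoms: none
Why: Still–Gennari olefination, in which fast irreversible collapse of the kinetic adduct of the trifluoroethyl phosphonate should give the Z-trisubstituted enoate, the phosphonate C–H being the most acidic site so that one equivalent of base leaves the ketol alone, and the ester bond to the hindered C3 oxygen is already in place so no Z-acid has to be activated.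

**Compound list**

1 | 3-bromo-4-methylphenol | Cc1ccc(O)cc1Br | starting material
2 | (3-bromo-4-methylphenoxy)triisopropylsilane | Cc1ccc(O[Si](C(C)C)(C(C)C)C(C)C)cc1Br | intermediate
3 | allyl alcohol | C=CCO | starting material
4 | 3-{2-methyl-5-[(triisopropylsilyl)oxy]phenyl}propanal | Cc1ccc(O[Si](C(C)C)(C(C)C)C(C)C)cc1CCC=O | intermediate
5 | ethyltriphenylphosphonium iodide | CC[P+](c1ccccc1)(c1ccccc1)c1ccccc1.[I-] | starting material
6 | ethylidenetriphenylphosphorane | CC=P(c1ccccc1)(c1ccccc1)c1ccccc1 | intermediate
7 | (1-iodoethyl)triphenylphosphonium iodide | CC(I)[P+](c1ccccc1)(c1ccccc1)c1ccccc1.[I-] | intermediate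
8 | (1-iodoethylidene)triphenylphosphorane | CC(I)=P(c1ccccc1)(c1ccccc1)c1ccccc1 | intermediate
9 | triisopropyl{3-[(3Z)-4-iodopent-3-en-1-yl]-4-methylphenoxy}silane | Cc1ccc(O[Si](C(C)C)(C(C)C)C(C)C)cc1CC/C=C(/C)I | intermediate
10 | 3-[(3Z)-4-iodopent-3-en-1-yl]-4-methylphenol | Cc1ccc(O)cc1CC/C=C(/C)I | intermediate
11 | (4aR)-4a,5-dimethyl-7,8-dihydronaphthalen-2(4aH)-one | CC1=CCCC2=CC(=O)C=C[C@]12C | intermediate
12 | (4aR)-4a,5-dimethyl-4,4a,7,8-tetrahydronaphthalen-2(3H)-one | CC1=CCCC2=CC(=O)CC[C@]12C | intermediate
13 | acetone | CC(C)=O | starting material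
14 | lithium cross-conjugated dienolate of 12 | CC1=CCCC2=CC([O-])=CC[C@]12C.[Li+] | intermediate
15 | (4aR)-3-(2-hydroxypropan-2-yl)-4a,5-dimethyl-4,4a,7,8-tetrahydronaphthalen-2(3H)-one, C7 epimers | CC1=CCCC2=CC(=O)C(C(C)(C)O)C[C@]12C | intermediate
16 | tertiary methanesulfonate of 15 | CC1=CCCC2=CC(=O)C(C(C)(C)OS(C)(=O)=O)C[C@]12C | intermediate
17 | (5R)-eremophila-3,7(11),9-trien-8-one | CC1=CCCC2=CC(=O)C(=C(C)C)C[C@]12C | intermediate
18 | 3-alpha,9-alpha-diboryl-8-beta-boryloxy-10-alpha-H-eremophil-7(11)-ene (drawn with BH2 groups) | B[C@@H]1CC[C@H]2[C@H](B)[C@@H](OB)C(=C(C)C)C[C@]2(C)[C@H]1C | intermediate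
19 | (3R,4R,5R,8S,9S,10R)-eremophil-7(11)-ene-3,8,9-triol | O[C@@H]1CC[C@H]2[C@H](O)[C@@H](O)C(=C(C)C)C[C@]2(C)[C@H]1C | intermediate
20 | (3R,4R,5R,9S,10R)-3,9-dihydroxyeremophil-7(11)-en-8-one | O[C@@H]1CC[C@H]2[C@H](O)C(=O)C(=C(C)C)C[C@]2(C)[C@H]1C | intermediate
21 | ethyl 2-[bis(2,2,2-trifluoroethoxy)phosphoryl]propanoate | CCOC(=O)C(C)P(=O)(OCC(F)(F)F)OCC(F)(F)F | starting material
22 | 2-[bis(2,2,2-trifluoroethoxy)phosphoryl]propanoic acid | OC(=O)C(C)P(=O)(OCC(F)(F)F)OCC(F)(F)F | intermediate
23 | angelic acid | C/C=C(/C)C(=O)O | starting material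
24 | 2-bromoethanol | OCCBr | starting material
25 | 2-hydroxyethyl (Z)-2-methylbut-2-enoate | C/C=C(/C)C(=O)OCCO | intermediate
26 | 2-oxoethyl (Z)-2-methylbut-2-enoate | C/C=C(/C)C(=O)OCC=O | intermediate
27 | 9-hydroxy-8-oxoeremophil-7(11)-en-3-yl 2-[bis(2,2,2-trifluoroethoxy)phosphoryl]propanoate (3R,4R,5R,9S,10R; epimers at the phosphonate carbon) | CC(C(=O)O[C@@H]1CC[C@H]2[C@H](O)C(=O)C(=C(C)C)C[C@]2(C)[C@H]1C)P(=O)(OCC(F)(F)F)OCC(F)(F)F | intermediate
28 | potassium carbanion of 27 | C[C-](C(=O)O[C@@H]1CC[C@H]2[C@H](O)C(=O)C(=C(C)C)C[C@]2(C)[C@H]1C)P(=O)(OCC(F)(F)F)OCC(F)(F)F.[K+] | intermediate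
29 | CNP0308665.1, (3R,4R,5R,9S,10R)-9-hydroxy-8-oxoeremophil-7(11)-en-3-yl (Z)-2-methyl-4-{[(Z)-2-methylbut-2-enoyl]oxy}but-2-enoate | C/C=C(/C)C(=O)OC/C=C(/C)C(=O)O[C@@H]1CC[C@H]2[C@H](O)C(=O)C(=C(C)C)C[C@]2(C)[C@H]1C | target

**Step count and risks**

Total step count: 15. Longest linear sequence: 12 (steps 1–10, 14, 15).

Steps most likely to fail:

**Step 5.** The closure may divert to alkenylation at the free ortho carbon C9 with rearomatisation, or to intermolecular O-alkenylation. The small acyclic alkenyl group may also give the ligand too little to discriminate the two phenoxide faces.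

The fallback inverts the polarity of ring B instead of relying on its nucleophilicity, and it sets out from 9.
- Iodine–lithium exchange (t-BuLi, Et2O, -78 °C) and Me3SiCl give the vinylsilane triisopropyl{4-methyl-3-[(3Z)-4-(trimethylsilyl)pent-3-en-1-yl]phenoxy}silane F1.
- Buffered Bu4NF frees 4-methyl-3-[(3Z)-4-(trimethylsilyl)pent-3-en-1-yl]phenol F2.
- A preformed C2-symmetric lactamide-type chiral aryl-λ3-iodane diacetate in (CF3)2CHOH/CH2Cl2 oxidises the phenol to a phenoxenium-type species whose charge sits on the methyl-bearing para carbon C5.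
- The silicon-bearing C4 attacks there (beta-silicon effect, so C3 cannot compete), the silyl group leaves, and the route is rejoined at 11.

**Step 9.** Three things may go wrong. The C9 borane may undergo beta-elimination with the neighbouring C8 boryloxy group. Borane may attack the tetrasubstituted C7=C11 bond. Facial selectivity at C10 may be incomplete.

The fallback separates the two alkenes and installs C9–O and C10–H by a radical hydration. It sets out from 17.
- 9-BBN (THF, 0 to 65 °C; NaOH, H2O2) reduces the ketone 1,2 and hydroborates only the unhindered ring A alkene. This gives (3R,4R,5R,8R)-eremophila-7(11),9-diene-3,8-diol F3.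
- MnO2 gives (3R,4R,5R)-3-hydroxyeremophila-7(11),9-dien-8-one F4.
- A Mukaiyama-type reductive hydration (Mn(dpm)3 with dpm = dipivaloylmethanate, PhSiH3, O2, iPrOH, then P(OEt)3) delivers a hydrogen atom to C10 anti to C14 and traps the C9 radical with oxygen on the alpha face. The route is rejoined at 20.

**Step 15.** The base may enolise the unprotected ketol, causing epimerisation at C9 or tautomerisation toward the diosphenol. Z selectivity may also erode on the bulky substrate.

The fallback moves the olefination off the terpenoid, so that no strong base meets the ketol. It sets out from 22.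
- DCC and 2-(trimethylsilyl)ethanol give 2-(trimethylsilyl)ethyl 2-[bis(2,2,2-trifluoroethoxy)phosphoryl]propanoate F5.
- Still–Gennari olefination with 26 gives 2-(trimethylsilyl)ethyl (Z)-2-methyl-4-{[(Z)-2-methylbut-2-enoyl]oxy}but-2-enoate F6.
- Bu4NF releases (Z)-2-methyl-4-{[(Z)-2-methylbut-2-enoyl]oxy}but-2-enoic acid F7.
- Yamaguchi esterification (2,4,6-trichlorobenzoyl chloride, Et3N, then DMAP, toluene) of 20 at the C3 hydroxyl, known to keep angelate-type geometry, rejoins the route at 29.

**Further compounds**

F1 | step 5 | triisopropyl{4-methyl-3-[(3Z)-4-(trimethylsilyl)pent-3-en-1-yl]phenoxy}silane | Cc1ccc(O[Si](C(C)C)(C(C)C)C(C)C)cc1CC/C=C(/C)[Si](C)(C)C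
F2 | step 5 | 4-methyl-3-[(3Z)-4-(trimethylsilyl)pent-3-en-1-yl]phenol | Cc1ccc(O)cc1CC/C=C(/C)[Si](C)(C)C
F3 | step 9 | (3R,4R,5R,8R)-eremophila-7(11),9-diene-3,8-diol | O[C@@H]1CCC2=C[C@@H](O)C(=C(C)C)C[C@]2(C)[C@H]1C
F4 | step 9 | (3R,4R,5R)-3-hydroxyeremophila-7(11),9-dien-8-one | O[C@@H]1CCC2=CC(=O)C(=C(C)C)C[C@]2(C)[C@H]1C
F5 | step 15 | 2-(trimethylsilyl)ethyl 2-[bis(2,2,2-trifluoroethoxy)phosphoryl]propanoate | C[Si](C)(C)CCOC(=O)C(C)P(=O)(OCC(F)(F)F)OCC(F)(F)F
F6 | step 15 | 2-(trimethylsilyl)ethyl (Z)-2-methyl-4-{[(Z)-2-methylbut-2-enoyl]oxy}but-2-enoate | C/C=C(/C)C(=O)OC/C=C(/C)C(=O)OCC[Si](C)(C)C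
F7 | step 15 | (Z)-2-methyl-4-{[(Z)-2-methylbut-2-enoyl]oxy}but-2-enoic acid | C/C=C(/C)C(=O)OC/C=C(/C)C(=O)O
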